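Follow the rate of side product, not the amounts.

| flask | starting material | reagent | second substrate | remark | time |
|---|---|---|---|---|---|
| summer | 0.10 M | 1 equiv | 0.50 equiv | run made earlier |  |
| midnight | 0.14 M | 1 equiv | 0.50 equiv | run made earlier |  |
| dawn | 0.22 M | 1 equiv | 0.50 equiv | run made earlier |  |
| noon | 0.10 M | 1.5 equiv | 0.50 equiv | run made earlier |  |
| theta | 0.10 M (fed, over 2.5 d) | 1.00 equiv | 0.500 equiv | all else is in the flask from the start; the feed brings no volume worth counting | 3.0 d |
| gamma | 0.10 M (fed, over 6.0 h) | 1.00 equiv | 0.500 equiv | all else is in the flask from the start; the feed brings no volume worth counting | 3.0 d |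
| epsilon | 0.10 M | 1.00 equiv | 0.500 equiv | everything together at the start | 3.0 d |
| zeta | 0.10 M | 1.00 equiv (fed, over 2.5 d) | 0.500 equiv | all else is in the flask from the start; the feed brings no volume worth counting | 3.0 d |



- summer (time / d: side product / %, target / %): 0.417: 33.0, 33.2; 0.833: 50.9, 21.7; 1.25: 61.5, 16.0; 1.67: 67.8, 10.6; 2.00: 70.7, 10.3; 2.50: 74.9, 6.6; 3.00: 77.5, 6.0
- midnight (time / d: side product / %, target / %): 0.208: 25.4, 38.9; 0.333: 35.8, 33.5; 0.417: 41.7, 31.1; 0.625: 52.6, 24.4; 1.04: 64.3, 15.7; 1.67: 74.2, 9.5; 2.50: 82.3, 5.8
- dawn (time / d: side product / %, target / %): 0.333: 47.5, 31.4; 0.625: 63.8, 21.3; 1.04: 75.1, 13.1; 1.25: 78.6, 11.0; 1.67: 82.1, 7.3; 2.08: 85.1, 6.1; 2.50: 88.1, 4.9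
- noon (time / d: side product / %, target / %): 0.208: 20.3, 47.6; 0.333: 28.8, 43.5; 0.625: 43.4, 33.3; 1.25: 60.9, 19.5; 2.50: 76.3, 9.0

(scatter of a reading: 0.5 percentage points)

1. the flask with the highest amount of side product, in percent of the starting material charged ("all alike" if they lie within 1.5 percentage points) (theta / gamma / epsilon / zeta / all alike)
2. final side product, as a percentage of the starting material charged, in theta
3. final side product, as a percentage of the starting material charged, in gamma
4. final side product, as a percentage of the starting material charged, in epsilon
5. final side product, as a percentage of the starting material charged, in zeta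

Between 0.417 d and 0.833 d the summer run gains side product at 0.430 d⁻¹ in shares of the charge, with target near 27.5 % and starting material, read as what the two products leave, near 30.6 %. Dividing that rate by both shares gives 5.12 d⁻¹: the capture constant, a second-order rate constant taken at 0.10 M, meaning the share of the charge turned into side product per day with both shares full. Dawn gives 11.8 d⁻¹ on 2.20 times the charge, so the reading grows with the charge.

By the last summer interval the rate is 0.0520 d⁻¹, down 8.27-fold. Target share fell 4.36-fold, starting-material share 1.75-fold. Late hours add little, so epsilon, with summer's charges, should end near 77.5 %.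

Feeds are reckoned here by their delay. A species fed at a steady rate enters on average 1.25 d late in theta and in zeta, later than the 0.125 d in gamma. Gamma's feed ends before summer's first reading. This reckoning puts epsilon first and gamma next, with theta and zeta below them, and it does not order those two.

The forecast differs: zeta first, with 90 % there, 77.5 % in epsilon, 73 % in gamma and 52 % in theta, on the ground that “Zeta keeps starting material in excess while target forms slowly”.

The flasks give 77.9 % in epsilon, 75.6 % in gamma, 72.5 % in zeta and 46.4 % in theta. At 3.00 d zeta holds 11.6 % of target against 5.69 % in epsilon, on 15.9 % and 16.4 % of starting material. The capture constant turns these into 0.0948 d⁻¹ for zeta and 0.0478 d⁻¹ for epsilon, so zeta is still gaining about twice as fast.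

    starting material + reagent ⇌ target (K = 31.0 L mol⁻¹, k = 0.0544 L mol⁻¹ min⁻¹)
    second substrate + reagent ⇌ second product (K = 24.1 L mol⁻¹, k = 0.00460 L mol⁻¹ min⁻¹)
    2 reagent → homo dimer (k = 0.00654 L mol⁻¹ min⁻¹)
    starting material + target → side product (k = 0.0182 L mol⁻¹ min⁻¹)

In a neighbour of epsilon charged with 0.025 M, a quarter of the charge, the constant becomes 1.28 d⁻¹, and summer's early shares, held for 3.0 d without slowing, give 32.3 %. The computed flask gives 40.7 %, with 48.2 % still starting material.

(Readings and results are simulated with made-up constants; scatter was added.)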